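**Retrosynthetic overview**
1. All twenty skeletal carbons are bought as all-E geranylgeraniol 1; its acetate 2 is the only acyclic intermediate.
2. Key disconnection: C4–C5 and C9–C10 of the decalin are cut together. Ring A, then ring B, close in one enantioselective proton-initiated cascade of 2 through the C8 cation 3 to the Δ7 bicycle 4. C5, C9 and C10 are all set here.
3. The C17 oxygen is disconnected as an allylic C–H oxidation of the ring methyl of 4 (gives 5); the C17 acetate is the last bond made (5 to target 6).

Assumption: all-E geranylgeraniol counts as a commercial starting material, and the (R)-configured acid gives the natural (5S,10S) fold as it does with related homofarnesyl substrates (if the sense is opposite here, the (S) acid is used).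

**Step 1**
Reactants: 1 (2E,6E,10E)-geranylgeraniol
Product: 2 (2E,6E,10E)-geranylgeranyl acetate
Conditions: Ac2O (1.5 equiv), pyridine (3 equiv), 4-(dimethylamino)pyridine (DMAP, 5 mol%), CH2Cl2, 0 °C to rt, 2 h
Reagents that add atoms: acetic anhydride, CC(=O)OC(C)=O
Why: DMAP-catalysed O-acylation of a primary allylic alcohol; no stereocentre is involved, the alkene geometry is untouched, and the acetate deactivates the neighbouring alkene for step 2.

**Step 2**
Reactants: 2 (2E,6E,10E)-geranylgeranyl acetate
Product: 4 (5S,9S,10S)-labda-7,13E-dien-15-yl acetate, via 15-acetoxylabd-13E-en-8-yl cation 3 (not isolated)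
Conditions: (R)-2'-[(2-fluorophenyl)methoxy]-1,1'-binaphthalen-2-ol (2.2 equiv), SnCl4 (2.0 equiv), toluene, −78 °C, 48–72 h; pyridine then aq NaHCO3 quench at −78 °C
Reagents that add atoms: none
Why: Enantioselective proton-initiated cationic polyene cyclization with a chiral Lewis-acid-assisted Brønsted acid (Yamamoto type): face-selective protonation of the terminal isopropylidene starts a chair–chair cascade in which the E geometry of both internal alkenes gives the trans ring fusion (5α-H, 10β-CH3) and the equatorial 9β side chain, the absolute sense being set by the acid; cation 3 loses a C7 proton to give the trisubstituted Δ7 alkene (as farnesyl acetate gives drimenyl acetate); the C13=C14 alkene, deactivated by its SnCl4-complexed allylic acetate, does not add to 3; the step is a net isomerization and the binaphthol ether is recovered.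

**Step 3**
Reactants: 4 (5S,9S,10S)-labda-7,13E-dien-15-yl acetate
Product: 5 (5S,9R,10S)-17-hydroxylabda-7,13E-dien-15-yl acetate
Conditions: SeO2 (0.3 equiv), t-BuOOH (5.5 M in decane, 3 equiv), CH2Cl2, 0 °C to rt, 24 h
Reagents that add atoms: tert-butyl hydroperoxide (terminal oxidant, source of the oxygen), CC(C)(C)OO; selenium dioxide (oxygen carrier), O=[Se]=O
Why: Catalytic SeO2/t-BuOOH allylic oxidation (Riley oxidation, Sharpless conditions): ene reaction with selenium bonding to the less substituted C7 and hydrogen taken from the C17 methyl (CH3 preferred over the hindered tertiary C9–H), then a [2,3]-sigmatropic shift that restores C7=C8 and places oxygen on C17, as in drimenyl acetate; the C13=C14 alkene is deactivated by its allylic acetate as in geranyl acetate; no stereocentre is touched (the 9R label only reflects the new CIP priority of C8).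

**Step 4**
Reactants: 5 (5S,9R,10S)-17-hydroxylabda-7,13E-dien-15-yl acetate
Product: 6 (5S,9R,10S)-labda-7,13E-diene-15,17-diyl diacetate (CNP0257931.1)
Conditions: Ac2O (1.5 equiv), pyridine (3 equiv), DMAP (5 mol%), CH2Cl2, 0 °C to rt, 2 h
Reagents that add atoms: acetic anhydride, CC(=O)OC(C)=O
Why: DMAP-catalysed acylation of the primary allylic C17 alcohol under non-ionizing conditions; no stereocentre or alkene is affected.

**Compound list**
1 | (2E,6E,10E)-geranylgeraniol (3,7,11,15-tetramethylhexadeca-2,6,10,14-tetraen-1-ol) | OC/C=C(\C)CC/C=C(\C)CC/C=C(\C)CCC=C(C)C | starting material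
2 | (2E,6E,10E)-geranylgeranyl acetate | CC(=O)OC/C=C(\C)CC/C=C(\C)CC/C=C(\C)CCC=C(C)C | intermediate
3 | 15-acetoxylabd-13E-en-8-yl cation (trans-decalin, tertiary cation at C8; not isolated) | CC(=O)OC/C=C(\C)CC[C@H]1[C+](C)CC[C@H]2C(C)(C)CCC[C@]12C | intermediate
4 | (5S,9S,10S)-labda-7,13E-dien-15-yl acetate (trans-decalin, 5α-H, 10β-CH3, 9β side chain, C7=C8 with C17 methyl) | CC(=O)OC/C=C(\C)CC[C@H]1C(C)=CC[C@H]2C(C)(C)CCC[C@]12C | intermediate
5 | (5S,9R,10S)-17-hydroxylabda-7,13E-dien-15-yl acetate | CC(=O)OC/C=C(\C)CC[C@H]1C(CO)=CC[C@H]2C(C)(C)CCC[C@]12C | intermediate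
6 | (5S,9R,10S)-labda-7,13E-diene-15,17-diyl diacetate | CC(=O)OC/C=C(\C)CC[C@H]1C(COC(C)=O)=CC[C@H]2C(C)(C)CCC[C@]12C | target

**Totals**
Total step count: 4. Longest linear sequence: 4.

**Steps most likely to fail, with fallbacks**

Step 2 (highest risk). The cascade may stall after ring A, give Δ8(17) or Δ8 alkene isomers, run on to a tricycle, or give only moderate ee. The fallback sets out from 2 and returns at 4. The two rings are closed in two separate, relayed operations. The same chiral acid at −78 °C, stopped early, is used only for ring A and gives monocyclic (2E,6E)-3,7-dimethyl-9-[(1S)-2,6,6-trimethylcyclohex-2-en-1-yl]nona-2,6-dien-1-yl acetate F1, in which C5 is already set. F1 is then treated with ClSO3H in 2-nitropropane at −78 °C. This reprotonates the ring alkene to the C10 cation and closes ring B through a chair transition state under control of C5, arriving at 4.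

Step 3. SeO2 may attack C9–H or over-oxidize C17 to the enal. The fallback sets out from 4 and returns at 5.
- mCPBA (1.05 equiv), NaHCO3, CH2Cl2, 0 °C epoxidizes the electron-richer ring alkene from the α face (away from the C10 methyl) to 7α,8α-epoxylabd-13E-en-15-yl acetate F2.
- Cp2TiCl (trivalent titanium, 2.2 equiv, made from Cp2TiCl2 and Mn dust, THF, rt) opens F2 homolytically at C8; trapping of the tertiary radical and β-hydride loss from C17 give 7α-hydroxylabda-8(17),13E-dien-15-yl acetate F3.
- Ph3SiOReO3 (2 mol%) with N,O-bis(trimethylsilyl)acetamide in Et2O at 0 °C transposes the allylic alcohol and traps the primary isomer as 17-(trimethylsilyloxy)labda-7,13E-dien-15-yl acetate F4.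
- Aqueous citric acid in THF frees 5.

F3 is also what SeO2 makes from any Δ8(17) isomer carried over from step 2, so that material can be fed in at this point.

Step 4. Low intrinsic risk; it matters if 5 is hard to free from selenium residues or enal, or if the ee needs raising. The fallback sets out from 5 and returns at 6. K2CO3 in MeOH at rt removes the C15 acetate to give (5S,9R,10S)-labda-7,13E-diene-15,17-diol F5. F5 is purified as the diol (crystallization or chiral-phase chromatography, which is also the place to raise ee). It is then acetylated at both primary allylic hydroxyls with Ac2O, pyridine and DMAP to give 6.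

**Further compounds**
F1 | step 2 | (2E,6E)-3,7-dimethyl-9-[(1S)-2,6,6-trimethylcyclohex-2-en-1-yl]nona-2,6-dien-1-yl acetate | CC(=O)OC/C=C(\C)CC/C=C(\C)CC[C@@H]1C(C)=CCCC1(C)C
F2 | step 3 | 7α,8α-epoxylabd-13E-en-15-yl acetate | CC(=O)OC/C=C(\C)CC[C@H]1[C@]3(C)O[C@@H]3C[C@H]2C(C)(C)CCC[C@]12C
F3 | step 3 | 7α-hydroxylabda-8(17),13E-dien-15-yl acetate | CC(=O)OC/C=C(\C)CC[C@H]1C(=C)[C@H](O)C[C@H]2C(C)(C)CCC[C@]12C
F4 | step 3 | 17-(trimethylsilyloxy)labda-7,13E-dien-15-yl acetate | CC(=O)OC/C=C(\C)CC[C@H]1C(CO[Si](C)(C)C)=CC[C@H]2C(C)(C)CCC[C@]12C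
F5 | step 4 | (5S,9R,10S)-labda-7,13E-diene-15,17-diol | OC/C=C(\C)CC[C@H]1C(CO)=CC[C@H]2C(C)(C)CCC[C@]12C
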